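**Retrosynthetic overview**
1. Feature: ring D of the inden-1-one (C3a, C4, C5, C6, C7, C7a) is a 1,3-dioxygenated benzene (O on C4 and C6) fused at C3a–C7a. Its six carbons are taken as three alkynes: C7a≡C7 of an ethynyl ketone on C1, C3a≡C4 of an alkynyl ether on C3, and C5≡C6 of methoxyacetylene.
2. Key disconnection: RhCl(PPh3)3-catalysed (2+2+2) cyclotrimerisation of the cis-enediynone with methoxyacetylene forms C3a–C7a, C4–C5 and C6–C7 and closes the five-membered ring and ring D together; BCl3 then frees the five phenols.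
3. Enediynone: the ethynyl ketone comes from an N-methoxy-N-methylamide and HC≡CMgBr, the alkynyl ether from Negishi coupling of tert-butoxyethynylzinc chloride with a (Z)-enol triflate, and the triflate from a β-keto amide made by C-acylation of the ring B arylacetamide with the ring C aroyl chloride.
4. Rings A–B: the diaryl ether is made by SNAr of an ortho-allylphenol (Claisen rearrangement) on a 2-fluorobenzaldehyde; the allyl group is cut down to the acetic acid side chain.
5. Ring order: rings A, B and C are bought as arenes; the five-membered ring and ring D are formed last and together.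

Key step: step 19

Remark on the chemistry: ring A = benzoate ring, ring B = central aryloxyphenyl ring on C2, ring C = 2,6-dioxygenated tolyl ring on C3, ring D = benzo ring of the indenone.
Remark on the chemistry: the C4 oxygen is brought in as a ready-made tert-butyl alkynyl ether by cross-coupling. An ynolate on C3 would be conjugated through C2=C3 with the C1 carboxyl group, so its O-silylation is not relied on; the tert-butyl ether falls with the benzyl ethers in the last step.
Remark on the chemistry: the arrangement needed for the cyclisation (C1 carbonyl cis to the C3 alkyne) has the CIP descriptor Z in the enol triflate and E in the enyne amide and the ynone, because the ring C aryl group outranks the alkynyl ether on C3.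
Assumption: 2-(benzyloxy)-4-methoxybenzaldehyde and 2,6-difluoro-4-methylbenzaldehyde are taken as catalogue compounds.

**Route**

Step 1
Reactants: 1 2-(benzyloxy)-4-methoxybenzaldehyde
Product: 3 2-(benzyloxy)-4-methoxyphenol, via aryl formate 2 (not isolated)
Conditions: mCPBA, CH2Cl2, 0 °C→rt; then K2CO3, MeOH, rt
Reagents that add atoms: mCPBA (3-chloroperoxybenzoic acid), O=C(OO)c1cccc(Cl)c1
Why: Baeyer–Villiger oxidation with migration of the electron-rich aryl group, followed by methanolysis of the formate (a Dakin-type sequence), should turn the formyl carbon into the phenol oxygen that lies para to the methoxy group.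

Step 2
Reactants: 3 2-(benzyloxy)-4-methoxyphenol
Product: 4 1-(allyloxy)-2-(benzyloxy)-4-methoxybenzene
Conditions: allyl bromide, K2CO3, acetone, reflux
Reagents that add atoms: allyl bromide, C=CCBr
Why: Williamson O-allylation of the phenoxide should be clean because the phenol is the only acidic site.

Step 3
Reactants: 4 1-(allyloxy)-2-(benzyloxy)-4-methoxybenzene
Product: 5 2-allyl-6-(benzyloxy)-4-methoxyphenol
Conditions: PhNEt2, 190 °C, argon
Reagents that add atoms: none
Why: Aromatic Claisen rearrangement ([3,3] shift, then tautomerisation) should deliver the allyl group to the only free ortho position, since the other ortho carbon carries the benzyloxy group and the para carbon the methoxy group.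

Step 4
Reactants: 6 2,6-difluoro-4-methylbenzaldehyde
Product: 7 2-(benzyloxy)-6-fluoro-4-methylbenzaldehyde
Conditions: BnOH (1.0 equiv), NaH, THF, 0 °C→rt
Reagents that add atoms: benzyl alcohol, OCc1ccccc1
Why: Nucleophilic aromatic substitution of one fluoride ortho to the formyl group by sodium benzyloxide should stop after one exchange, because the first alkoxy group deactivates the ring towards the second.

Step 5
Reactants: 5 2-allyl-6-(benzyloxy)-4-methoxyphenol and 7 2-(benzyloxy)-6-fluoro-4-methylbenzaldehyde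
Product: 8 2-[2-allyl-6-(benzyloxy)-4-methoxyphenoxy]-6-(benzyloxy)-4-methylbenzaldehyde
Conditions: K2CO3, DMF, 100 °C, argon
Reagents that add atoms: none
Why: Nucleophilic aromatic substitution of the remaining fluoride, activated by the ortho formyl group, by the phenoxide of 5 should form the hindered ring A–ring B diaryl ether without a metal catalyst, and carbonate is too weak a base to isomerise the allyl group.

Step 6
Reactants: 8 2-[2-allyl-6-(benzyloxy)-4-methoxyphenoxy]-6-(benzyloxy)-4-methylbenzaldehyde
Product: 9 2-(benzyloxy)-6-[2-(benzyloxy)-4-methoxy-6-(2-oxoethyl)phenoxy]-4-methylbenzaldehyde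
Conditions: OsO4 (2 mol %), NaIO4, 2,6-lutidine, dioxane/H2O, rt; used crude
Reagents that add atoms: OsO4 (catalytic), O=[Os](=O)(=O)=O; NaIO4 (terminal oxidant), [Na+].[O-]I(=O)(=O)=O
Why: Lemieux–Johnson cleavage (dihydroxylation by OsO4 and periodate scission) should cut the terminal alkene to the arylacetaldehyde and leave the aryl aldehyde, the benzyl ethers and the electron-rich rings untouched.

Step 7
Reactants: 9 2-(benzyloxy)-6-[2-(benzyloxy)-4-methoxy-6-(2-oxoethyl)phenoxy]-4-methylbenzaldehyde
Product: 10 2-(benzyloxy)-6-[2-(benzyloxy)-6-(carboxymethyl)-4-methoxyphenoxy]-4-methylbenzoic acid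
Conditions: NaClO2, NaH2PO4, 2-methyl-2-butene, t-BuOH/H2O, 0 °C→rt
Reagents that add atoms: sodium chlorite, [Na+].[O-]Cl=O
Why: Pinnick oxidation should convert both aldehydes into carboxylic acids, the 2-methyl-2-butene scavenger protecting the electron-rich rings from hypochlorous acid.

Step 8
Reactants: 10 2-(benzyloxy)-6-[2-(benzyloxy)-6-(carboxymethyl)-4-methoxyphenoxy]-4-methylbenzoic acid
Product: 11 methyl 2-(benzyloxy)-6-[2-(benzyloxy)-4-methoxy-6-(2-methoxy-2-oxoethyl)phenoxy]-4-methylbenzoate
Conditions: MeI, K2CO3, DMF, rt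
Reagents that add atoms: iodomethane, CI
Why: SN2 O-alkylation of both carboxylates should also esterify the hindered 2,6-disubstituted benzoic acid, which resists Fischer esterification.

Step 9
Reactants: 11 methyl 2-(benzyloxy)-6-[2-(benzyloxy)-4-methoxy-6-(2-methoxy-2-oxoethyl)phenoxy]-4-methylbenzoate
Product: 12 methyl 2-(benzyloxy)-6-{2-(benzyloxy)-4-methoxy-6-[2-(methoxy(methyl)amino)-2-oxoethyl]phenoxy}-4-methylbenzoate
Conditions: MeNH(OMe)·HCl, i-PrMgCl, THF, −20→0 °C
Reagents that add atoms: N,O-dimethylhydroxylamine hydrochloride, CNOC.Cl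
Why: Ester aminolysis by the chloromagnesium amide of N,O-dimethylhydroxylamine should take place only at the unhindered arylacetate, the ring A benzoate being shielded on both sides.

Step 10
Reactants: 13 methyl 2,6-dihydroxy-4-methylbenzoate
Product: 14 methyl 2,6-bis(benzyloxy)-4-methylbenzoate
Conditions: BnBr, K2CO3, DMF, 60 °C
Reagents that add atoms: benzyl bromide, BrCc1ccccc1
Why: Williamson O-benzylation of both phenols should go to completion with excess bromide, the ester being inert to carbonate.

Step 11
Reactants: 14 methyl 2,6-bis(benzyloxy)-4-methylbenzoate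
Product: 15 2,6-bis(benzyloxy)-4-methylbenzoic acid
Conditions: KOH, DMSO/H2O, 90 °C; then aq. HCl
Reagents that add atoms: potassium hydroxide, [K+].[OH-]
Why: Saponification of the hindered benzoate needs the poorly solvated hydroxide of aqueous DMSO at elevated temperature, conditions that benzyl ethers tolerate.

Step 12
Reactants: 15 2,6-bis(benzyloxy)-4-methylbenzoic acid
Product: 16 2,6-bis(benzyloxy)-4-methylbenzoyl chloride
Conditions: (COCl)2, DMF (cat.), CH2Cl2, 0 °C→rt; used crude
Reagents that add atoms: oxalyl chloride, O=C(Cl)C(=O)Cl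
Why: Chlorination of the acid through the chloroiminium species formed from DMF and oxalyl chloride should give the acid chloride under conditions that leave the benzyl ethers intact.

Step 13
Reactants: 12 methyl 2-(benzyloxy)-6-{2-(benzyloxy)-4-methoxy-6-[2-(methoxy(methyl)amino)-2-oxoethyl]phenoxy}-4-methylbenzoate and 16 2,6-bis(benzyloxy)-4-methylbenzoyl chloride
Product: 17 β-keto amide methyl 2-(benzyloxy)-6-{2-(benzyloxy)-6-[1-(2,6-bis(benzyloxy)-4-methylphenyl)-3-(methoxy(methyl)amino)-1,3-dioxopropan-2-yl]-4-methoxyphenoxy}-4-methylbenzoate (racemic)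
Conditions: LiN(SiMe3)2 (2.2 equiv), THF, −78 °C; then 16, −78→−20 °C
Reagents that add atoms: none
Why: Claisen-type C-acylation of the lithium enolate of the arylacetamide by the aroyl chloride should be driven to completion by deprotonation of the more acidic β-keto amide with the second equivalent of base, while at −78 °C the enolate should not attack the shielded ring A ester, and the new stereocentre forms as a racemate that is removed in step 14.

Step 14
Reactants: 17 β-keto amide
Product: 18 (Z)-enol triflate methyl 2-(benzyloxy)-6-{2-(benzyloxy)-6-[(1Z)-1-(2,6-bis(benzyloxy)-4-methylphenyl)-3-(methoxy(methyl)amino)-3-oxo-1-(trifluoromethylsulfonyloxy)prop-1-en-2-yl]-4-methoxyphenoxy}-4-methylbenzoate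
Conditions: LiN(SiMe3)2, THF, −78 °C; N-(5-chloro-2-pyridyl)bis(trifluoromethanesulfonimide), −78→0 °C
Reagents that add atoms: N-(5-chloro-2-pyridyl)bis(trifluoromethanesulfonimide), O=S(=O)(N(c1ccc(Cl)cn1)S(=O)(=O)C(F)(F)F)C(F)(F)F
Why: O-sulfonylation of the lithium-chelated enolate, in which the enolate oxygen and the amide carbonyl are held cis, should give the (Z)-enol triflate, and the N-aryl triflimide does not activate the tertiary amide as Tf2O would.

Step 15
Reactants: 19 trichloroethylene
Product: 20 (E)-1-tert-butoxy-1,2-dichloroethene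
Conditions: KOt-Bu, THF, −78 °C→rt
Reagents that add atoms: potassium tert-butoxide, CC(C)(C)[O-].[K+]
Why: Base-induced loss of HCl from trichloroethylene to dichloroacetylene and anti addition of tert-butoxide across it is the standard route to (E)-1,2-dichlorovinyl ethers.

Step 16
Reactants: 18 (Z)-enol triflate and 20 (E)-1-tert-butoxy-1,2-dichloroethene
Product: 23 (2E)-enyne N-methoxy-N-methylamide (amide carbonyl cis to the alkynyl ether), via lithium tert-butoxyacetylide 21 (not isolated), via tert-butoxyethynylzinc chloride 22 (not isolated)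
Conditions: 20, n-BuLi (2 equiv per 20), THF, −78 °C; ZnCl2, −78→0 °C; then 18, Pd(PPh3)4 (5 mol %), THF, rt, kept below 25 °C
Reagents that add atoms: none
Why: Deprotonation, loss of LiCl and chlorine–lithium exchange convert 20 into the lithium alkoxyacetylide, and Negishi coupling of its zinc derivative with the enol triflate at zerovalent palladium should proceed with retention of the alkene geometry, a slim alkynylzinc being the nucleophile best suited to the congested C3.

Step 17
Reactants: 23 (2E)-enyne N-methoxy-N-methylamide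
Product: 24 (4E)-enediynone methyl 2-(benzyloxy)-6-{2-(benzyloxy)-6-[(4E)-5-(2,6-bis(benzyloxy)-4-methylphenyl)-7-tert-butoxy-3-oxohepta-4-ene-1,6-diyn-4-yl]-4-methoxyphenoxy}-4-methylbenzoate
Conditions: HC≡CMgBr (excess), THF, 0 °C; poured into cold aq. NH4Cl; used at once
Reagents that add atoms: ethynylmagnesium bromide, C#C[Mg]Br
Why: Addition of the ethynyl Grignard reagent to the N-methoxy-N-methylamide gives a stable magnesium chelate that releases the ketone only on quench (Weinreb ketone synthesis), so the sensitive cross-conjugated ethynyl ketone is unmasked directly before the cyclisation, while the alkynyl ether and the hindered ring A ester are inert to the Grignard reagent.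

Step 18
Reactants: 25 chloroacetaldehyde dimethyl acetal
Product: 27 methoxyacetylene, via sodium methoxyacetylide 26 (not isolated)
Conditions: NaNH2 (3 equiv), liq. NH3, −33 °C; then cold aq. NaCl; distilled into toluene at −78 °C
Reagents that add atoms: none
Why: Twofold elimination (HCl and methanol) from the chloroacetal by NaNH2 gives the sodium acetylide, and the aqueous quench liberates the volatile alkoxyacetylene, which is used as a cold toluene solution.

Step 19
Reactants: 24 (4E)-enediynone and 27 methoxyacetylene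
Product: 28 methyl 2-(benzyloxy)-6-{2-(benzyloxy)-6-[3-(2,6-bis(benzyloxy)-4-methylphenyl)-4-tert-butoxy-6-methoxy-1-oxo-1H-inden-2-yl]-4-methoxyphenoxy}-4-methylbenzoate
Conditions: RhCl(PPh3)3 (10 mol %), 27 (10 equiv), toluene, 20–30 °C, slow addition of 24
Reagents that add atoms: none
Why: Proposed new method: loss of PPh3 from RhCl(PPh3)3 lets monovalent rhodium bind the electron-poor ynone alkyne and the electron-rich alkynyl ether of 24, which are held cis on C2=C3, and oxidative coupling gives a trivalent rhodacyclopentadiene with the new bond C3a–C7a and rhodium bonded to C7 and C4; insertion of methoxyacetylene and C–C reductive elimination then form C4–C5 and C6–C7 and return monovalent rhodium. The closest known reaction type is the RhCl(PPh3)3- or CpCo(CO)2-catalysed (2+2+2) cyclotrimerisation of 1,6-diynes, diynones among them, with terminal alkynes including alkoxyacetylenes; what lacks precedent is a diyne whose alkynyl ether terminus is in push–pull conjugation with a terminal ynone. The five-membered ring closes in the oxidative coupling (exo with respect to both triple bonds, the 1,6-diyne mode), and ring D closes in the insertion and reductive elimination sequence, a formal (4+2) of the rhodacycle with the third alkyne. No stereocentre is formed. The step needs regioselective insertion of methoxyacetylene (methoxy carbon to C7, CH to C4, giving the 4,6- and not the 4,5-dioxygenated ring), which the bulky tert-butoxy group on C4 against the hydrogen on C7 should secure, in line with the meta preference of RhCl(PPh3)3 for 1,6-diynes with one substituted terminus; it also needs cross- over homo-trimerisation, which the tethered diyne, the excess of 27 and the slow addition of 24 should secure.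

Step 20
Reactants: 28 tert-butyl tetrabenzyl ether of the target
Product: 29 Ascomindone B
Conditions: BCl3, C6HMe5, CH2Cl2, −78→−40 °C; MeOH quench
Reagents that add atoms: none
Why: Lewis acid cleavage of the four benzyl ethers and the tert-butyl ether by BCl3, with pentamethylbenzene as a non-basic cation scavenger that prevents C-benzylation of the electron-rich rings, should leave the two aryl methyl ethers (neither is ortho to a carbonyl group), the methyl ester and the indenone intact at low temperature.

**Compound list**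
1 | 2-(benzyloxy)-4-methoxybenzaldehyde | O=Cc1ccc(OC)cc1OCc1ccccc1 | starting material
2 | 2-(benzyloxy)-4-methoxyphenyl formate | O=COc1ccc(OC)cc1OCc1ccccc1 | intermediate
3 | 2-(benzyloxy)-4-methoxyphenol | Oc1ccc(OC)cc1OCc1ccccc1 | intermediate
4 | 1-(allyloxy)-2-(benzyloxy)-4-methoxybenzene | C=CCOc1ccc(OC)cc1OCc1ccccc1 | intermediate
5 | 2-allyl-6-(benzyloxy)-4-methoxyphenol | C=CCc1cc(OC)cc(OCc2ccccc2)c1O | intermediate
6 | 2,6-difluoro-4-methylbenzaldehyde | O=Cc1c(F)cc(C)cc1F | starting material
7 | 2-(benzyloxy)-6-fluoro-4-methylbenzaldehyde | O=Cc1c(F)cc(C)cc1OCc1ccccc1 | intermediate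
8 | 2-[2-allyl-6-(benzyloxy)-4-methoxyphenoxy]-6-(benzyloxy)-4-methylbenzaldehyde | C=CCc1cc(OC)cc(OCc2ccccc2)c1Oc1cc(C)cc(OCc2ccccc2)c1C=O | intermediate
9 | 2-(benzyloxy)-6-[2-(benzyloxy)-4-methoxy-6-(2-oxoethyl)phenoxy]-4-methylbenzaldehyde | O=CCc1cc(OC)cc(OCc2ccccc2)c1Oc1cc(C)cc(OCc2ccccc2)c1C=O | intermediate
10 | 2-(benzyloxy)-6-[2-(benzyloxy)-6-(carboxymethyl)-4-methoxyphenoxy]-4-methylbenzoic acid | OC(=O)Cc1cc(OC)cc(OCc2ccccc2)c1Oc1cc(C)cc(OCc2ccccc2)c1C(=O)O | intermediate
11 | methyl 2-(benzyloxy)-6-[2-(benzyloxy)-4-methoxy-6-(2-methoxy-2-oxoethyl)phenoxy]-4-methylbenzoate | COC(=O)Cc1cc(OC)cc(OCc2ccccc2)c1Oc1cc(C)cc(OCc2ccccc2)c1C(=O)OC | intermediate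
12 | methyl 2-(benzyloxy)-6-{2-(benzyloxy)-4-methoxy-6-[2-(methoxy(methyl)amino)-2-oxoethyl]phenoxy}-4-methylbenzoate | CON(C)C(=O)Cc1cc(OC)cc(OCc2ccccc2)c1Oc1cc(C)cc(OCc2ccccc2)c1C(=O)OC | intermediate
13 | methyl 2,6-dihydroxy-4-methylbenzoate | COC(=O)c1c(O)cc(C)cc1O | starting material
14 | methyl 2,6-bis(benzyloxy)-4-methylbenzoate | COC(=O)c1c(OCc2ccccc2)cc(C)cc1OCc1ccccc1 | intermediate
15 | 2,6-bis(benzyloxy)-4-methylbenzoic acid | OC(=O)c1c(OCc2ccccc2)cc(C)cc1OCc1ccccc1 | intermediate
16 | 2,6-bis(benzyloxy)-4-methylbenzoyl chloride | O=C(Cl)c1c(OCc2ccccc2)cc(C)cc1OCc1ccccc1 | intermediate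
17 | methyl 2-(benzyloxy)-6-{2-(benzyloxy)-6-[1-(2,6-bis(benzyloxy)-4-methylphenyl)-3-(methoxy(methyl)amino)-1,3-dioxopropan-2-yl]-4-methoxyphenoxy}-4-methylbenzoate (β-keto amide, racemic) | CON(C)C(=O)C(C(=O)c1c(OCc2ccccc2)cc(C)cc1OCc1ccccc1)c1cc(OC)cc(OCc2ccccc2)c1Oc1cc(C)cc(OCc2ccccc2)c1C(=O)OC | intermediate
18 | methyl 2-(benzyloxy)-6-{2-(benzyloxy)-6-[(1Z)-1-(2,6-bis(benzyloxy)-4-methylphenyl)-3-(methoxy(methyl)amino)-3-oxo-1-(trifluoromethylsulfonyloxy)prop-1-en-2-yl]-4-methoxyphenoxy}-4-methylbenzoate (enol triflate, OTf cis to the amide carbonyl) | CON(C)C(=O)/C(c1cc(OC)cc(OCc2ccccc2)c1Oc1cc(C)cc(OCc2ccccc2)c1C(=O)OC)=C(/c1c(OCc2ccccc2)cc(C)cc1OCc1ccccc1)OS(=O)(=O)C(F)(F)F | intermediate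
19 | trichloroethylene | ClC=C(Cl)Cl | starting material
20 | (E)-1-tert-butoxy-1,2-dichloroethene | Cl/C=C(/Cl)OC(C)(C)C | intermediate
21 | lithium tert-butoxyacetylide | [Li]C#COC(C)(C)C | intermediate
22 | tert-butoxyethynylzinc chloride | Cl[Zn]C#COC(C)(C)C | intermediate
23 | methyl 2-(benzyloxy)-6-{2-(benzyloxy)-6-[(2E)-3-(2,6-bis(benzyloxy)-4-methylphenyl)-5-tert-butoxy-1-(methoxy(methyl)amino)-1-oxopent-2-en-4-yn-2-yl]-4-methoxyphenoxy}-4-methylbenzoate (amide carbonyl cis to the alkynyl ether) | CON(C)C(=O)/C(c1cc(OC)cc(OCc2ccccc2)c1Oc1cc(C)cc(OCc2ccccc2)c1C(=O)OC)=C(/c1c(OCc2ccccc2)cc(C)cc1OCc1ccccc1)C#COC(C)(C)C | intermediate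
24 | methyl 2-(benzyloxy)-6-{2-(benzyloxy)-6-[(4E)-5-(2,6-bis(benzyloxy)-4-methylphenyl)-7-tert-butoxy-3-oxohepta-4-ene-1,6-diyn-4-yl]-4-methoxyphenoxy}-4-methylbenzoate (ketone cis to the alkynyl ether) | C#CC(=O)/C(c1cc(OC)cc(OCc2ccccc2)c1Oc1cc(C)cc(OCc2ccccc2)c1C(=O)OC)=C(/c1c(OCc2ccccc2)cc(C)cc1OCc1ccccc1)C#COC(C)(C)C | intermediate
25 | chloroacetaldehyde dimethyl acetal | COC(CCl)OC | starting material
26 | sodium methoxyacetylide | [Na]C#COC | intermediate
27 | methoxyacetylene | C#COC | intermediate
28 | methyl 2-(benzyloxy)-6-{2-(benzyloxy)-6-[3-(2,6-bis(benzyloxy)-4-methylphenyl)-4-tert-butoxy-6-methoxy-1-oxo-1H-inden-2-yl]-4-methoxyphenoxy}-4-methylbenzoate | COC(=O)c1c(OCc2ccccc2)cc(C)cc1Oc1c(OCc2ccccc2)cc(OC)cc1C1=C(c2c(OCc3ccccc3)cc(C)cc2OCc2ccccc2)c2c(OC(C)(C)C)cc(OC)cc2C1=O | intermediate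
29 | Ascomindone B, methyl 2-{2-[3-(2,6-dihydroxy-4-methylphenyl)-4-hydroxy-6-methoxy-1-oxo-1H-inden-2-yl]-6-hydroxy-4-methoxyphenoxy}-6-hydroxy-4-methylbenzoate | COC(=O)c1c(O)cc(C)cc1Oc1c(O)cc(OC)cc1C1=C(c2c(O)cc(C)cc2O)c2c(O)cc(OC)cc2C1=O | target

**Step count**
Total: 20 steps. Longest linear sequence: 14 steps (1, 2, 3, 5, 6, 7, 8, 9, 13, 14, 16, 17, 19, 20).

**Steps most likely to fail**

Step 19 (proposed new method). What may go wrong: homo-oligomerisation of methoxyacetylene outruns the cross-reaction, the push–pull enediynone decomposes at rhodium (loss of 2-methylpropene from the alkynyl ether, or vinylidene chemistry at the terminal ynone), or methoxyacetylene inserts in the other orientation. The fallback replaces the alkynyl ether terminus by an alkynylsilane and introduces the C4 oxygen by oxidation; it sets out from 18 and comes back at 29. Sonogashira coupling of 18 with benzyl(ethynyl)dimethylsilane F1 (made from HC≡CMgBr and benzylchlorodimethylsilane) under PdCl2(PPh3)2, CuI and Et3N in THF would give the silyl enyne amide F2. HC≡CMgBr as in step 17 would give the silyl enediynone F3. Cyclotrimerisation of F3 with 27 under RhCl(PPh3)3 would give the C4-silyl indenone F4; a silyl-terminated 1,6-diyne with a terminal alkyne is an established substrate pair with the same meta preference. Fluoride-triggered Tamao–Fleming oxidation (Bu4NF, THF, 0 °C; then H2O2, KHCO3, MeOH) would give the C4 phenol F5, and BCl3 with C6HMe5 as in step 20 would give 29.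

Step 16. What may go wrong: oxidative addition and transmetalation are slow at the congested C3, and the alkoxyacetylide is lost by protonation or by elimination of 2-methylpropene before it couples. The fallback separates the making of the acetylide from the coupling; it sets out from 20 and 18 and comes back at 23. The acetylide 21 would be trapped with Bu3SnCl to give tributyl(tert-butoxyethynyl)stannane F6, which can be purified and stored cold. Stille coupling of F6 with 18 under Pd(PPh3)4, CuI and LiCl in DMF at rt would then give 23 under neutral conditions.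

Step 17. What may go wrong: addition to the hindered, conjugated amide is incomplete, and the liberated N,O-dimethylhydroxylamine adds in conjugate fashion to the terminal ynone during the quench. The fallback builds the ketone by a redox sequence in which no amine is released next to the ynone; it sets out from 23 and comes back at 24. Reduction of 23 with i-Bu2AlH in THF at −78 °C would give the enal F7. Addition of HC≡CMgBr at −78 °C would give the propargylic alcohol F8 (racemic), and MnO2 in CH2Cl2 at rt would oxidise this doubly activated alcohol to 24 under neutral conditions.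

**Further compounds**
F1 | step 19 | benzyl(ethynyl)dimethylsilane | C#C[Si](C)(C)Cc1ccccc1
F2 | step 19 | silyl enyne amide, methyl 2-(benzyloxy)-6-{2-(benzyloxy)-6-[(2Z)-5-(benzyldimethylsilyl)-3-(2,6-bis(benzyloxy)-4-methylphenyl)-1-(methoxy(methyl)amino)-1-oxopent-2-en-4-yn-2-yl]-4-methoxyphenoxy}-4-methylbenzoate | CON(C)C(=O)/C(c1cc(OC)cc(OCc2ccccc2)c1Oc1cc(C)cc(OCc2ccccc2)c1C(=O)OC)=C(/c1c(OCc2ccccc2)cc(C)cc1OCc1ccccc1)C#C[Si](C)(C)Cc1ccccc1
F3 | step 19 | silyl enediynone, methyl 2-(benzyloxy)-6-{2-(benzyloxy)-6-[(4Z)-7-(benzyldimethylsilyl)-5-(2,6-bis(benzyloxy)-4-methylphenyl)-3-oxohepta-4-ene-1,6-diyn-4-yl]-4-methoxyphenoxy}-4-methylbenzoate | C#CC(=O)/C(c1cc(OC)cc(OCc2ccccc2)c1Oc1cc(C)cc(OCc2ccccc2)c1C(=O)OC)=C(/c1c(OCc2ccccc2)cc(C)cc1OCc1ccccc1)C#C[Si](C)(C)Cc1ccccc1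
F4 | step 19 | C4-silyl indenone, methyl 2-(benzyloxy)-6-{2-(benzyloxy)-6-[4-(benzyldimethylsilyl)-3-(2,6-bis(benzyloxy)-4-methylphenyl)-6-methoxy-1-oxo-1H-inden-2-yl]-4-methoxyphenoxy}-4-methylbenzoate | COC(=O)c1c(OCc2ccccc2)cc(C)cc1Oc1c(OCc2ccccc2)cc(OC)cc1C1=C(c2c(OCc3ccccc3)cc(C)cc2OCc2ccccc2)c2c([Si](C)(C)Cc3ccccc3)cc(OC)cc2C1=O
F5 | step 19 | C4 phenol, methyl 2-(benzyloxy)-6-{2-(benzyloxy)-6-[3-(2,6-bis(benzyloxy)-4-methylphenyl)-4-hydroxy-6-methoxy-1-oxo-1H-inden-2-yl]-4-methoxyphenoxy}-4-methylbenzoate | COC(=O)c1c(OCc2ccccc2)cc(C)cc1Oc1c(OCc2ccccc2)cc(OC)cc1C1=C(c2c(OCc3ccccc3)cc(C)cc2OCc2ccccc2)c2c(O)cc(OC)cc2C1=O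
F6 | step 16 | tributyl(tert-butoxyethynyl)stannane | CCCC[Sn](CCCC)(CCCC)C#COC(C)(C)C
F7 | step 17 | enal, methyl 2-(benzyloxy)-6-{2-(benzyloxy)-6-[(2E)-3-(2,6-bis(benzyloxy)-4-methylphenyl)-5-tert-butoxy-1-oxopent-2-en-4-yn-2-yl]-4-methoxyphenoxy}-4-methylbenzoate | O=C/C(c1cc(OC)cc(OCc2ccccc2)c1Oc1cc(C)cc(OCc2ccccc2)c1C(=O)OC)=C(/c1c(OCc2ccccc2)cc(C)cc1OCc1ccccc1)C#COC(C)(C)C
F8 | step 17 | propargylic alcohol (racemic), methyl 2-(benzyloxy)-6-{2-(benzyloxy)-6-[(4E)-5-(2,6-bis(benzyloxy)-4-methylphenyl)-7-tert-butoxy-3-hydroxyhepta-4-ene-1,6-diyn-4-yl]-4-methoxyphenoxy}-4-methylbenzoate | C#CC(O)/C(c1cc(OC)cc(OCc2ccccc2)c1Oc1cc(C)cc(OCc2ccccc2)c1C(=O)OC)=C(/c1c(OCc2ccccc2)cc(C)cc1OCc1ccccc1)C#COC(C)(C)C
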